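**Assumption:** geometrically pure (E)-geranylacetone is purchased, and the squalene–hopene cyclase biocatalyst (a catalyst, not a starting material) is prepared by standard expression in E. coli.

## Retrosynthetic overview

1. Last C–C bond: C4'–C5' of the side chain, by B-alkyl Suzuki coupling of a ring-bearing C14 (E)-vinyl iodide with a C11 homoallyl borane.
2. The C11 piece comes from geraniol (both of its E-olefins are carried over): silylation, SeO2 oxidation of the E-methyl, oxidation to the enal, Wittig methylenation, then 9-BBN hydroboration.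
3. The (E)-vinyl iodide comes from Zr-catalysed carboalumination/iodination of a terminal alkyne, made from the C13 hydroxy methyl ketone.
4. The hydroxy ketone comes from hydrolysis of the trans-fused bicyclic enol ether formed by enzymatic cation–olefin cyclization of (E)-geranylacetone.
5. Ring order: the cyclohexane is the only carbocycle and is formed first (step 1), together with a temporary dihydropyran that is opened in step 2. Both stereocentres are set in step 1.

## Route

**Step 1**
Reactants: 1, (E)-geranylacetone [(5E)-6,10-dimethylundeca-5,9-dien-2-one]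
Product: 2, (4aS,8aS)-2,5,5,8a-tetramethyl-4a,5,6,7,8,8a-hexahydro-4H-chromene (trans-fused bicyclic enol ether)
Conditions: squalene–hopene cyclase (AacSHC, E. coli whole cells), citrate buffer pH 6.0, 0.1% SDS, 35 °C, 48–72 h
Reagents that add atoms: none
Why: Enzymatic polyene (cation–olefin) cyclization: the cyclase protonates the terminal alkene in a chair fold, and C–C bond formation and capture by the ketone oxygen occur anti across the 5E alkene, giving the trans ring fusion, with the enzyme fixing the (4aS,8aS) absolute sense.

**Step 2**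
Reactants: 2, bicyclic enol ether
Product: 3, 4-[(1S,2S)-2-hydroxy-2,6,6-trimethylcyclohexyl]butan-2-one
Conditions: 0.5 M aq. HCl, THF, 0 °C → rt
Reagents that add atoms: water, O
Why: Acid-catalysed enol ether hydrolysis cleaves only the acetal-type C2–O bond, so the tertiary C–O stereocentre is retained and the methyl ketone is released.

**Step 3**
Reactants: 3, hydroxy ketone
Product: 4, (1S,2S)-2-(but-3-yn-1-yl)-1,3,3-trimethylcyclohexan-1-ol
Conditions: LDA (2.2 equiv), THF, −78 °C; ClP(O)(OEt)2 (1.1 equiv), −78 → 0 °C; then LDA (3 equiv), −78 °C → rt; aq. NH4Cl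
Reagents that add atoms: none
Why: Negishi one-pot methyl ketone → terminal alkyne conversion (kinetic enol phosphate, then elimination); the hindered tertiary alkoxide is a spectator and no stereocentre is touched.

**Step 4**
Reactants: 4, alkynol
Product: 5, (1S,2S)-2-[(3E)-4-iodo-3-methylbut-3-en-1-yl]-1,3,3-trimethylcyclohexan-1-ol
Conditions: Me3Al (3.5 equiv), Cp2ZrCl2 (0.5 equiv), CH2Cl2, 0 °C → rt; then I2, THF, −30 → 0 °C
Reagents that add atoms: trimethylaluminium, C[Al](C)C (adds CH3); iodine, II (adds I)
Why: Negishi Zr-catalysed carboalumination adds Me and Al syn with Al on the terminal carbon, and iodinolysis proceeds with retention, giving the E-trisubstituted vinyl iodide; the OH is masked in situ as its aluminium alkoxide.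

**Step 5**
Reactants: 6, geraniol
Product: 7, tert-butyl{[(2E)-3,7-dimethylocta-2,6-dien-1-yl]oxy}dimethylsilane
Conditions: TBSCl, imidazole, CH2Cl2, 0 °C → rt
Reagents that add atoms: tert-butyldimethylsilyl chloride, CC(C)(C)[Si](C)(C)Cl
Why: Standard silyl protection of the primary allylic alcohol; an allylic silyl ether, unlike an acetate, is inert to Pd(0) in step 9.

**Step 6**
Reactants: 7, geranyl TBS ether
Product: 8, (2E,6E)-8-[(tert-butyldimethylsilyl)oxy]-2,6-dimethylocta-2,6-dien-1-ol
Conditions: SeO2 (0.3 equiv), t-BuOOH (3 equiv), salicylic acid (cat.), CH2Cl2, 0 °C → rt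
Reagents that add atoms: selenium dioxide, O=[Se]=O, with tert-butyl hydroperoxide, CC(C)(C)OO (adds O)
Why: SeO2 allylic oxidation (ene reaction then [2,3]-shift) is selective for the E-methyl of the more electron-rich distal alkene and gives the E-allylic alcohol.

**Step 7**
Reactants: 8, allylic alcohol
Product: 9, (2E,6E)-8-[(tert-butyldimethylsilyl)oxy]-2,6-dimethylocta-2,6-dienal
Conditions: activated MnO2 (15 equiv), CH2Cl2, rt
Reagents that add atoms: none
Why: Chemoselective MnO2 oxidation of the allylic alcohol without E/Z isomerization; any aldehyde already formed in step 6 converges here.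

**Step 8**
Reactants: 9, enal
Product: 10, tert-butyldimethyl{[(2E,6E)-3,7-dimethylnona-2,6,8-trien-1-yl]oxy}silane
Conditions: Ph3PCH3Br, n-BuLi, THF, −78 → 0 °C
Reagents that add atoms: methyltriphenylphosphonium bromide, C[P+](c1ccccc1)(c1ccccc1)c1ccccc1.[Br-] (adds CH2)
Why: Wittig methylenation of the enal gives the terminal 1,3-diene and leaves the trisubstituted E-alkenes unchanged.

**Step 9**
Reactants: 10, triene (1.4 equiv); 5, vinyl iodide
Product: 11, (1S,2S)-2-[(3E,7E,11E)-13-[(tert-butyldimethylsilyl)oxy]-3,7,11-trimethyltrideca-3,7,11-trien-1-yl]-1,3,3-trimethylcyclohexan-1-ol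
Conditions: 10, 9-BBN, THF, 0 °C → rt, 3 h; then 3 M aq. Cs2CO3, 5, Pd(dppf)Cl2 (5 mol%), AsPh3 (10 mol%), DMF, rt
Reagents that add atoms: none (9-BBN delivers only H)
Why: 9-BBN hydroborates only the monosubstituted vinyl terminus (anti-Markovnikov) to give the homoallyl borane, and the B-alkyl Suzuki–Miyaura coupling with the vinyl iodide is stereoretentive, so all three alkenes are E.

**Step 10**
Reactants: 11, TBS ether
Product: 12, preluffariellolide A
Conditions: TBAF, THF, 0 °C → rt
Reagents that add atoms: none
Why: Fluoride-mediated desilylation frees the primary allylic alcohol without affecting the tertiary alcohol, the alkenes or the stereocentres.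

## Compound list

1 | (E)-geranylacetone | CC(=O)CC/C=C(\C)CCC=C(C)C | starting material
2 | (4aS,8aS)-2,5,5,8a-tetramethyl-4a,5,6,7,8,8a-hexahydro-4H-chromene | CC1=CC[C@H]2C(C)(C)CCC[C@]2(C)O1 | intermediate
3 | 4-[(1S,2S)-2-hydroxy-2,6,6-trimethylcyclohexyl]butan-2-one | CC(=O)CC[C@H]1C(C)(C)CCC[C@]1(C)O | intermediate
4 | (1S,2S)-2-(but-3-yn-1-yl)-1,3,3-trimethylcyclohexan-1-ol | C#CCC[C@H]1C(C)(C)CCC[C@]1(C)O | intermediate
5 | (1S,2S)-2-[(3E)-4-iodo-3-methylbut-3-en-1-yl]-1,3,3-trimethylcyclohexan-1-ol | I/C=C(\C)CC[C@H]1C(C)(C)CCC[C@]1(C)O | intermediate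
6 | geraniol | CC(C)=CCC/C(C)=C/CO | starting material
7 | geranyl TBS ether | CC(C)=CCC/C(C)=C/CO[Si](C)(C)C(C)(C)C | intermediate
8 | (2E,6E)-8-(TBS-oxy)-2,6-dimethylocta-2,6-dien-1-ol | OC/C(C)=C/CC/C(C)=C/CO[Si](C)(C)C(C)(C)C | intermediate
9 | (2E,6E)-8-(TBS-oxy)-2,6-dimethylocta-2,6-dienal | O=C/C(C)=C/CC/C(C)=C/CO[Si](C)(C)C(C)(C)C | intermediate
10 | TBS ether of (2E,6E)-3,7-dimethylnona-2,6,8-trien-1-ol | C=C/C(C)=C/CC/C(C)=C/CO[Si](C)(C)C(C)(C)C | intermediate
11 | TBS ether of preluffariellolide A | C/C(=C\CO[Si](C)(C)C(C)(C)C)CC/C=C(\C)CC/C=C(\C)CC[C@H]1C(C)(C)CCC[C@]1(C)O | intermediate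
12 | preluffariellolide A, (1S,2S)-2-[(3E,7E,11E)-13-hydroxy-3,7,11-trimethyltrideca-3,7,11-trien-1-yl]-1,3,3-trimethylcyclohexan-1-ol | C/C(=C\CO)CC/C=C(\C)CC/C=C(\C)CC[C@H]1C(C)(C)CCC[C@]1(C)O | target

## Summary

Total steps: 10 (9 if steps 1 and 2 are telescoped).
Longest linear sequence: 6 (steps 5–10 from geraniol; the geranylacetone branch, steps 1–4, 9, 10, is also 6).

Steps most likely to fail, with fallbacks:

1. **Step 1 (enzymatic cyclization).** The risk is enzyme availability and low conversion on a small C13 substrate. Fallback: use a stoichiometric chiral proton source instead (BINOL-monoether·SnCl4 Lewis-acid-assisted Brønsted acid, toluene, −78 °C) on 1; the ee is expected to be lower and would need enrichment (for example, chiral chromatography of 4).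
2. **Step 3 (ketone → alkyne on the unprotected δ-hydroxy ketone).** The risks are enolization regiochemistry and phosphorylation of the alkoxide. Fallback: reach 4 without a ketone by cyclizing (E)-5,9-dimethyldeca-4,8-dienoic acid to the trans-δ-lactone, reducing to the lactol with DIBAL-H, and applying Ohira–Bestmann homologation.
3. **Step 9 (diene hydroboration / B-alkyl Suzuki).** The risks are over-hydroboration and β-hydride elimination. Fallback: join the fragments as C15 + C10 by allyl sulfone alkylation: quench the alkenylalane of step 4 with paraformaldehyde to get the (E)-allylic alcohol, convert it to the allylic chloride, alkylate lithiated (2E,6E)-8-(phenylsulfonyl)geranyl TBS ether, then remove the sulfone with Pd(dppp)Cl2/LiBHEt3.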